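**Plan**

- Retrosynthetic cuts, in order: the phenol O–Si bond; C9′–C10′ (allyl sulfone alkylation, then C–S hydrogenolysis); C21′–C22′ (allyl–vinyl Stille coupling); the chroman O1–C8a bond; the aryl C4a–C4 bond (B-alkyl Suzuki). One bought arene and three C15 units remain, all from (2E,6E)-farnesol.
- Forward: farnesol → Sharpless epoxide → (S)-alkynol 8, the common chiral block. 8 → (S)-nerolidol → Suzuki coupling with bromoarene 4 → closure of the pyran ring (the only ring formed) → ω-bromide 17. Separately, 8 → vinylstannane 22, joined to chloro sulfone 21 to give the C30 sulfone 23. Then 23 + 17, desulfonylation, desilylation.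
- Enabling feature: the benzene ring of the chroman is 1,4-dioxygenated (C6–OH para to C8a–O1). Two-electron oxidation of a C6 phenol carrying a sacrificial OMe on C8a makes C8a an oxocarbenium-type carbon within reach of the C2 hydroxyl. After the ring O1–C2–C3–C4–C4a–C8a has closed, zinc re-aromatizes it with loss of the OMe.
- Stereochemistry: C2 (S) and C24′ (S) are the same carbinol carbon of 8, set once by the L-(+)-tartrate Sharpless epoxidation; neither C–O bond is broken afterwards. The E-trisubstituted alkenes come from farnesol, and E-C22′=C23′ from syn-hydrostannation.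

Key step: step 9

Remark: chroman atoms are numbered O1–C8a and side-chain carbons C1′ (on C2) to C33′. The target is read as (2S,24′S), so both carbinol carbons have the spatial arrangement of (S)-nerolidol.

**Route**

Step 1
Reactants: 1 2,3-dimethylanisole
Product: 2 1-(4-methoxy-2,3-dimethylphenyl)ethanone
Conditions: AcCl, AlCl3, CH2Cl2, 0 °C
Reagents that add atoms: acetyl chloride, CC(=O)Cl
Why: Friedel–Crafts acylation should go para to the methoxy group, the only strongly activated and unhindered position.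

Step 2
Reactants: 2 1-(4-methoxy-2,3-dimethylphenyl)ethanone
Product: 3 4-methoxy-2,3-dimethylphenyl acetate
Conditions: mCPBA, TFA (cat.), CH2Cl2, rt
Reagents that add atoms: 3-chloroperoxybenzoic acid, OOC(=O)c1cccc(Cl)c1
Why: In this Baeyer–Villiger oxidation the electron-rich 4-methoxyaryl group migrates in preference to methyl, so the acetyl group becomes the acetate that masks the future C6 oxygen.

Step 3
Reactants: 3 4-methoxy-2,3-dimethylphenyl acetate
Product: 4 5-bromo-4-methoxy-2,3-dimethylphenyl acetate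
Conditions: NBS, MeCN, 0 °C → rt, dark
Reagents that add atoms: N-bromosuccinimide, O=C1CCC(=O)N1Br
Why: Electrophilic aromatic bromination; with the phenol acylated the methoxy group is the dominant director, so bromine should enter ortho to OMe (para to the 2-methyl), at the carbon that becomes C4a.

Step 4
Reactants: 5 (2E,6E)-farnesol
Product: 6 (2S,3S)-2,3-epoxy-(6E)-farnesol
Conditions: Ti(OiPr)4 (5 mol %), L-(+)-diethyl tartrate (7 mol %), t-BuOOH, 4 Å MS, CH2Cl2, −20 °C
Reagents that add atoms: tert-butyl hydroperoxide, CC(C)(C)OO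
Why: Sharpless asymmetric epoxidation touches only the allylic C2=C3 alkene, and the L-(+)-tartrate–titanium complex delivers oxygen to the face that gives the (2S,3S)-epoxide, which fixes the carbinol configuration used for both stereocentres of the target.

Step 5
Reactants: 6 (2S,3S)-2,3-epoxy-(6E)-farnesol
Product: 7 (2R,3S,6E)-1-chloro-2,3-epoxy-3,7,11-trimethyldodeca-6,10-diene
Conditions: PPh3, CCl4, NaHCO3 (cat.), reflux
Reagents that add atoms: carbon tetrachloride, ClC(Cl)(Cl)Cl
Why: Appel chlorination replaces the primary hydroxyl under neutral conditions that leave the trisubstituted epoxide and its C3 configuration untouched (the C2 descriptor changes by priority only).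

Step 6
Reactants: 7 (2R,3S,6E)-1-chloro-2,3-epoxy-3,7,11-trimethyldodeca-6,10-diene
Product: 8 (3S,6E)-3,7,11-trimethyldodeca-6,10-dien-1-yn-3-ol
Conditions: n-BuLi (3.3 equiv), THF, −40 → −20 °C; then H2O
Reagents that add atoms: none
Why: Base-induced fragmentation of a 2,3-epoxy chloride (α-deprotonation, epoxide opening to a chlorovinyl alkoxide, then dehydrochlorination) should give the terminal alkyne, and since the C3–O bond is never broken the tertiary carbinol stays (S).

Step 7
Reactants: 8 (3S,6E)-3,7,11-trimethyldodeca-6,10-dien-1-yn-3-ol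
Product: 9 (3S,6E)-nerolidol
Conditions: H2 (1 atm), Lindlar catalyst, quinoline, hexane, rt
Reagents that add atoms: none
Why: Lindlar semihydrogenation reduces only the terminal alkyne to the vinyl group and leaves the trisubstituted alkenes and the stereocentre alone.

Step 8
Reactants: 9 (3S,6E)-nerolidol; 4 5-bromo-4-methoxy-2,3-dimethylphenyl acetate
Product: 12 5-[(3S,6E)-3-hydroxy-3,7,11-trimethyldodeca-6,10-dien-1-yl]-4-methoxy-2,3-dimethylphenol, via B-alkyl-9-BBN adduct 10 (not isolated), via coupled aryl acetate 11 (not isolated)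
Conditions: 9-BBN (1.5 equiv), THF, 0 °C → rt; then 4, Pd(dppf)Cl2 (5 mol %), K3PO4 (3 M aq), THF/DMF, 50 °C; then K2CO3 (cat.), MeOH, rt
Reagents that add atoms: none
Why: Anti-Markovnikov hydroboration of the monosubstituted vinyl group by 9-BBN (trisubstituted alkenes react far more slowly) followed by B-alkyl Suzuki–Miyaura coupling forms the aryl–C4 bond, and base methanolysis of the acetate then frees the phenol without touching the stereocentre.

Step 9
Reactants: 12 5-[(3S,6E)-3-hydroxy-3,7,11-trimethyldodeca-6,10-dien-1-yl]-4-methoxy-2,3-dimethylphenol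
Product: 14 (2S)-2-[(3E)-4,8-dimethylnona-3,7-dien-1-yl]-2,7,8-trimethyl-3,4-dihydro-2H-chromen-6-ol, via 8a-methoxy ketal 13 (not isolated)
Conditions: PhI(OAc)2 (1.05 equiv), (CF3)2CHOH/CH2Cl2 (1:4), −20 → 0 °C; then Zn dust, AcOH, 0 °C → rt (one pot)
Reagents that add atoms: none
Why: PhI(OAc)2 ligates the C6 phenol and removes two electrons, giving a 4-methoxyphenoxenium ion whose positive charge sits on C8a as an O-methyl oxocarbenium; the C2 tertiary hydroxyl adds to this carbon and closes the pyran ring (O1–C2–C3–C4–C4a–C8a) in a 6-exo-trig mode onto the exocyclic C8a=O+Me unit, giving the 8a-methoxy ketal 13. Zn/AcOH then transfers two electrons to the cross-conjugated dienone, methanol leaves from C8a and the benzene ring returns, so the net change is replacement of the OMe helper by the side-chain oxygen. The closest known reaction types are the hypervalent-iodine oxidative dearomatization of 4-alkoxyphenols to quinone monoketals with an internal alcohol as nucleophile, and the reductive aromatization of 8a-alkoxy-chromen-6-ones (tocopherone-type ketals) to 6-chromanols. No new stereocentre reaches the product: C8a of 13 is formed as both epimers and is flattened on reduction, while C2 stays (S) because its C–O bond is never broken and the nerolidol oxygen becomes O1 with retention. The step needs attack at C8a and not at C5 (the other neighbour of C4a, also a six-membered closure), which the methoxy group secures by localizing the charge on C8a; it needs oxidation of the phenol and not of the alkenes, which follows because the iodane reacts only after O-ligation; and it needs loss of OMe and not of the ring oxygen in the reduction, where the alternative merely returns 12 for recycling.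

Step 10
Reactants: 14 (2S)-2-[(3E)-4,8-dimethylnona-3,7-dien-1-yl]-2,7,8-trimethyl-3,4-dihydro-2H-chromen-6-ol
Product: 15 {[(2S)-2-[(3E)-4,8-dimethylnona-3,7-dien-1-yl]-2,7,8-trimethyl-3,4-dihydro-2H-chromen-6-yl]oxy}tri(propan-2-yl)silane
Conditions: TIPSCl, imidazole, DMF, 40 °C
Reagents that add atoms: chlorotri(propan-2-yl)silane, CC(C)[Si](Cl)(C(C)C)C(C)C
Why: Silyl ether formation masks the oxidation-prone 6-chromanol against SeO2/t-BuOOH, organolithium and hydride reagents, and an aryl TIPS ether should survive these and fall to fluoride at the end.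

Step 11
Reactants: 15 {[(2S)-2-[(3E)-4,8-dimethylnona-3,7-dien-1-yl]-2,7,8-trimethyl-3,4-dihydro-2H-chromen-6-yl]oxy}tri(propan-2-yl)silane
Product: 16 (2E,6E)-2,6-dimethyl-9-[(2S)-2,7,8-trimethyl-6-{[tri(propan-2-yl)silyl]oxy}-3,4-dihydro-2H-chromen-2-yl]nona-2,6-dien-1-ol
Conditions: SeO2 (0.3 equiv), t-BuOOH, salicylic acid (cat.), CH2Cl2, 0 °C → rt, stopped at partial conversion
Reagents that add atoms: tert-butyl hydroperoxide, CC(C)(C)OO
Why: Catalytic SeO2/t-BuOOH allylic oxidation (ene reaction, then [2,3]-shift) attacks the (E)-methyl of the terminal trisubstituted alkene fastest and should give the (E)-allylic alcohol, the internal alkene reacting more slowly and unreacted 15 being recovered.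

Step 12
Reactants: 16 (2E,6E)-2,6-dimethyl-9-[(2S)-2,7,8-trimethyl-6-{[tri(propan-2-yl)silyl]oxy}-3,4-dihydro-2H-chromen-2-yl]nona-2,6-dien-1-ol
Product: 17 {[(2S)-2-[(3E,7E)-9-bromo-4,8-dimethylnona-3,7-dien-1-yl]-2,7,8-trimethyl-3,4-dihydro-2H-chromen-6-yl]oxy}tri(propan-2-yl)silane
Conditions: CBr4, PPh3, CH2Cl2, −20 → 0 °C
Reagents that add atoms: carbon tetrabromide, BrC(Br)(Br)Br
Why: Appel bromination converts the primary allylic alcohol into the bromide under neutral conditions without allylic transposition or loss of E geometry.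

Step 13
Reactants: 18 (2E,6E)-farnesyl bromide
Product: 19 [(2E,6E)-3,7,11-trimethyldodeca-2,6,10-trien-1-yl]sulfonylbenzene
Conditions: PhSO2Na, DMF, rt
Reagents that add atoms: sodium benzenesulfinate, [Na+].[O-]S(=O)c1ccccc1
Why: SN2 displacement of the primary allylic bromide by the sulfur of the sulfinate should give the allylic sulfone with the 2E geometry retained.

Step 14
Reactants: 19 [(2E,6E)-3,7,11-trimethyldodeca-2,6,10-trien-1-yl]sulfonylbenzene
Product: 20 (2E,6E,10E)-2,6,10-trimethyl-12-(phenylsulfonyl)dodeca-2,6,10-trien-1-ol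
Conditions: SeO2 (0.3 equiv), t-BuOOH, salicylic acid (cat.), CH2Cl2, rt, stopped at partial conversion
Reagents that add atoms: tert-butyl hydroperoxide, CC(C)(C)OO
Why: The same SeO2 allylic oxidation picks the (E)-methyl of the terminal isopropylidene, the alkene next to the electron-withdrawing sulfone being deactivated.

Step 15
Reactants: 20 (2E,6E,10E)-2,6,10-trimethyl-12-(phenylsulfonyl)dodeca-2,6,10-trien-1-ol
Product: 21 [(2E,6E,10E)-12-chloro-3,7,11-trimethyldodeca-2,6,10-trien-1-yl]sulfonylbenzene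
Conditions: PPh3, CCl4, reflux
Reagents that add atoms: carbon tetrachloride, ClC(Cl)(Cl)Cl
Why: Appel chlorination of a primary allylic alcohol should give the allylic chloride without rearrangement, the sulfone being inert.

Step 16
Reactants: 8 (3S,6E)-3,7,11-trimethyldodeca-6,10-dien-1-yn-3-ol
Product: 22 (1E,3S,6E)-3,7,11-trimethyl-1-(tributylstannyl)dodeca-1,6,10-trien-3-ol
Conditions: Bu3SnH, PdCl2(PPh3)2 (2 mol %), THF, 0 °C
Reagents that add atoms: tributyltin hydride, CCCC[SnH](CCCC)CCCC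
Why: Pd-catalysed syn-hydrostannation of the terminal alkyne, in which the bulky tertiary carbinol directs tin to the terminal carbon, should give the (E)-β-stannyl allylic alcohol with the carbinol untouched.

Step 17
Reactants: 21 [(2E,6E,10E)-12-chloro-3,7,11-trimethyldodeca-2,6,10-trien-1-yl]sulfonylbenzene; 22 (1E,3S,6E)-3,7,11-trimethyl-1-(tributylstannyl)dodeca-1,6,10-trien-3-ol
Product: 23 (6E,10S,11E,14E,18E,22E)-2,6,10,14,18,22-hexamethyl-24-(phenylsulfonyl)tetracosa-2,6,11,14,18,22-hexaen-10-ol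
Conditions: Pd2(dba)3 (2.5 mol %), AsPh3 (10 mol %), NMP, rt → 40 °C
Reagents that add atoms: none
Why: In this Stille allyl–vinyl cross-coupling the π-allyl-palladium from the allylic chloride couples with the vinylstannane at its unhindered CH2 terminus, forming C21′–C22′ with the E geometry of both partners retained and the free tertiary alcohol and the sulfone tolerated.

Step 18
Reactants: 23 (6E,10S,11E,14E,18E,22E)-2,6,10,14,18,22-hexamethyl-24-(phenylsulfonyl)tetracosa-2,6,11,14,18,22-hexaen-10-ol; 17 {[(2S)-2-[(3E,7E)-9-bromo-4,8-dimethylnona-3,7-dien-1-yl]-2,7,8-trimethyl-3,4-dihydro-2H-chromen-6-yl]oxy}tri(propan-2-yl)silane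
Product: 25 {[(2S)-2-[(3E,7E,11E,15E,19E,22E,24S,27E)-24-hydroxy-4,8,12,16,20,24,28,32-octamethyl-10-(phenylsulfonyl)tritriaconta-3,7,11,15,19,22,27,31-octaen-1-yl]-2,7,8-trimethyl-3,4-dihydro-2H-chromen-6-yl]oxy}tri(propan-2-yl)silane (both C10′ epimers), via dilithio sulfone 24 (not isolated)
Conditions: n-BuLi (2.1 equiv), THF/DMPU, −78 °C; then 17, −78 → −40 °C; then H2O
Reagents that add atoms: none
Why: Alkylation of an α-sulfonyl carbanion (allyl sulfone coupling): the second equivalent of base gives the sulfone-stabilized carbanion, which is far more nucleophilic towards the primary allylic bromide than the hindered tertiary alkoxide, and so forms C9′–C10′.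

Step 19
Reactants: 25 the C10′-sulfone (both epimers)
Product: 26 {[(2S)-2-[(3E,7E,11E,15E,19E,22E,24S,27E)-24-hydroxy-4,8,12,16,20,24,28,32-octamethyltritriaconta-3,7,11,15,19,22,27,31-octaen-1-yl]-2,7,8-trimethyl-3,4-dihydro-2H-chromen-6-yl]oxy}tri(propan-2-yl)silane
Conditions: PdCl2(dppp) (5 mol %), LiBHEt3 (4 equiv), THF, 0 °C
Reagents that add atoms: none
Why: In this Pd-catalysed reductive desulfonylation the π-allyl-palladium formed from the allylic sulfone takes hydride at its less substituted terminus (C10′), so the C11′=C12′ alkene keeps position and E geometry, while the tertiary alkoxide is too poor a leaving group to ionize.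

Step 20
Reactants: 26 the TIPS ether of the target
Product: 27 (2S)-2-[(3E,7E,11E,15E,19E,22E,24S,27E)-24-hydroxy-4,8,12,16,20,24,28,32-octamethyltritriaconta-3,7,11,15,19,22,27,31-octaen-1-yl]-2,7,8-trimethyl-3,4-dihydro-2H-chromen-6-ol (target)
Conditions: TBAF, THF, 0 °C, degassed; NH4Cl work-up
Reagents that add atoms: none
Why: Fluoride-mediated desilylation cleaves the aryl TIPS ether under non-acidic conditions that spare the tertiary allylic alcohol and the skipped diene.

**Compound list**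

1 | 2,3-dimethylanisole | COc1cccc(C)c1C | starting material
2 | 1-(4-methoxy-2,3-dimethylphenyl)ethanone | CC(=O)c1ccc(OC)c(C)c1C | intermediate
3 | 4-methoxy-2,3-dimethylphenyl acetate | CC(=O)Oc1ccc(OC)c(C)c1C | intermediate
4 | 5-bromo-4-methoxy-2,3-dimethylphenyl acetate | CC(=O)Oc1cc(Br)c(OC)c(C)c1C | intermediate
5 | (2E,6E)-farnesol | CC(C)=CCC/C(C)=C/CC/C(C)=C/CO | starting material
6 | (2S,3S)-2,3-epoxy-(6E)-farnesol | CC(C)=CCC/C(C)=C/CC[C@]1(C)O[C@H]1CO | intermediate
7 | (2R,3S,6E)-1-chloro-2,3-epoxy-3,7,11-trimethyldodeca-6,10-diene | CC(C)=CCC/C(C)=C/CC[C@]1(C)O[C@H]1CCl | intermediate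
8 | (3S,6E)-3,7,11-trimethyldodeca-6,10-dien-1-yn-3-ol | CC(C)=CCC/C(C)=C/CC[C@](C)(O)C#C | intermediate
9 | (3S,6E)-nerolidol | CC(C)=CCC/C(C)=C/CC[C@](C)(O)C=C | intermediate
10 | (6E)-1-(9-borabicyclo[3.3.1]nonan-9-yl)-3,7,11-trimethyldodeca-6,10-dien-3-ol, carbinol arranged as in 9 (descriptor 3R by priority only) | CC(C)=CCC/C(C)=C/CC[C@](C)(O)CCB1C2CCCC1CCC2 | intermediate
11 | 5-[(3S,6E)-3-hydroxy-3,7,11-trimethyldodeca-6,10-dien-1-yl]-4-methoxy-2,3-dimethylphenyl acetate | CC(C)=CCC/C(C)=C/CC[C@](C)(O)CCc1cc(OC(C)=O)c(C)c(C)c1OC | intermediate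
12 | 5-[(3S,6E)-3-hydroxy-3,7,11-trimethyldodeca-6,10-dien-1-yl]-4-methoxy-2,3-dimethylphenol | CC(C)=CCC/C(C)=C/CC[C@](C)(O)CCc1cc(O)c(C)c(C)c1OC | intermediate
13 | (2S)-2-[(3E)-4,8-dimethylnona-3,7-dien-1-yl]-8a-methoxy-2,7,8-trimethyl-2,3,4,8a-tetrahydro-6H-chromen-6-one (both C8a epimers) | CC(C)=CCC/C(C)=C/CC[C@@]1(C)CCC2=CC(=O)C(C)=C(C)C2(OC)O1 | intermediate
14 | (2S)-2-[(3E)-4,8-dimethylnona-3,7-dien-1-yl]-2,7,8-trimethyl-3,4-dihydro-2H-chromen-6-ol | CC(C)=CCC/C(C)=C/CC[C@@]1(C)CCc2cc(O)c(C)c(C)c2O1 | intermediate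
15 | TIPS ether of 14 | CC(C)=CCC/C(C)=C/CC[C@@]1(C)CCc2cc(O[Si](C(C)C)(C(C)C)C(C)C)c(C)c(C)c2O1 | intermediate
16 | (2E,6E)-2,6-dimethyl-9-[(2S)-2,7,8-trimethyl-6-{[tri(propan-2-yl)silyl]oxy}-3,4-dihydro-2H-chromen-2-yl]nona-2,6-dien-1-ol | OC/C(C)=C/CC/C(C)=C/CC[C@@]1(C)CCc2cc(O[Si](C(C)C)(C(C)C)C(C)C)c(C)c(C)c2O1 | intermediate
17 | {[(2S)-2-[(3E,7E)-9-bromo-4,8-dimethylnona-3,7-dien-1-yl]-2,7,8-trimethyl-3,4-dihydro-2H-chromen-6-yl]oxy}tri(propan-2-yl)silane | BrC/C(C)=C/CC/C(C)=C/CC[C@@]1(C)CCc2cc(O[Si](C(C)C)(C(C)C)C(C)C)c(C)c(C)c2O1 | intermediate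
18 | (2E,6E)-farnesyl bromide | CC(C)=CCC/C(C)=C/CC/C(C)=C/CBr | starting material
19 | [(2E,6E)-3,7,11-trimethyldodeca-2,6,10-trien-1-yl]sulfonylbenzene | CC(C)=CCC/C(C)=C/CC/C(C)=C/CS(=O)(=O)c1ccccc1 | intermediate
20 | (2E,6E,10E)-2,6,10-trimethyl-12-(phenylsulfonyl)dodeca-2,6,10-trien-1-ol | OC/C(C)=C/CC/C(C)=C/CC/C(C)=C/CS(=O)(=O)c1ccccc1 | intermediate
21 | [(2E,6E,10E)-12-chloro-3,7,11-trimethyldodeca-2,6,10-trien-1-yl]sulfonylbenzene | ClC/C(C)=C/CC/C(C)=C/CC/C(C)=C/CS(=O)(=O)c1ccccc1 | intermediate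
22 | (1E,3S,6E)-3,7,11-trimethyl-1-(tributylstannyl)dodeca-1,6,10-trien-3-ol | CC(C)=CCC/C(C)=C/CC[C@](C)(O)/C=C/[Sn](CCCC)(CCCC)CCCC | intermediate
23 | (6E,10S,11E,14E,18E,22E)-2,6,10,14,18,22-hexamethyl-24-(phenylsulfonyl)tetracosa-2,6,11,14,18,22-hexaen-10-ol | CC(C)=CCC/C(C)=C/CC[C@](C)(O)/C=C/C/C(C)=C/CC/C(C)=C/CC/C(C)=C/CS(=O)(=O)c1ccccc1 | intermediate
24 | dilithium salt of 23 (C10 alkoxide, C24 α-sulfonyl carbanion) | CC(C)=CCC/C(C)=C/CC[C@](C)([O-])/C=C/C/C(C)=C/CC/C(C)=C/CC/C(C)=C/[CH-]S(=O)(=O)c1ccccc1.[Li+].[Li+] | intermediate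
25 | TIPS ether of the target carrying PhSO2 on C10′ (both C10′ epimers) | CC(C)=CCC/C(C)=C/CC[C@](C)(O)/C=C/C/C(C)=C/CC/C(C)=C/CC/C(C)=C/C(C/C(C)=C/CC/C(C)=C/CC[C@@]1(C)CCc2cc(O[Si](C(C)C)(C(C)C)C(C)C)c(C)c(C)c2O1)S(=O)(=O)c1ccccc1 | intermediate
26 | TIPS ether of the target | CC(C)=CCC/C(C)=C/CC[C@](C)(O)/C=C/C/C(C)=C/CC/C(C)=C/CC/C(C)=C/CC/C(C)=C/CC/C(C)=C/CC[C@@]1(C)CCc2cc(O[Si](C(C)C)(C(C)C)C(C)C)c(C)c(C)c2O1 | intermediate
27 | (2S)-2-[(3E,7E,11E,15E,19E,22E,24S,27E)-24-hydroxy-4,8,12,16,20,24,28,32-octamethyltritriaconta-3,7,11,15,19,22,27,31-octaen-1-yl]-2,7,8-trimethyl-3,4-dihydro-2H-chromen-6-ol | CC(C)=CCC/C(C)=C/CC[C@](C)(O)/C=C/C/C(C)=C/CC/C(C)=C/CC/C(C)=C/CC/C(C)=C/CC/C(C)=C/CC[C@@]1(C)CCc2cc(O)c(C)c(C)c2O1 | target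

**Step count and risks**

Total steps: 20. Longest linear sequence: 12 steps (steps 4–12 and 18–20, from farnesol 5).

Steps most likely to fail:

1. Step 9. The hindered tertiary hydroxyl may lose the race for the oxidized ring to acetate or adventitious water, which would open the system to the quinone, or the reduction may cleave the ring C8a–O bond instead of C8a–OMe. The fallback sets out from 12 and comes back at 13; it separates oxidation from ring closure. 12 would be oxidized with PhI(OAc)2 in methanol, where solvent capture at C8a is fast and well precedented, to the quinone dimethyl monoketal 5-[(3S,6E)-3-hydroxy-3,7,11-trimethyldodeca-6,10-dien-1-yl]-4,4-dimethoxy-2,3-dimethylcyclohexa-2,5-dien-1-one F1. Acid-catalysed transketalization (PPTS cat., 4 Å MS, CH2Cl2) should then exchange one methoxy group for the tethered hydroxyl under thermodynamic control to give 13, which is reduced with Zn/AcOH to 14 as in step 9.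

2. Step 19. The palladium hydride may also hydrogenolyse the tertiary allylic C24′–O bond or move the C11′=C12′ double bond. The fallback sets out from 20 (using 17 and 22) and comes back at 26; it removes the sulfone before the allylic carbinol is present. 20 would be silylated (TBSCl, imidazole, DMF) to the TBS ether of 20 F2. Its α-sulfonyl carbanion (n-BuLi, THF, −78 °C) would be alkylated with 17 to the coupled C10′-sulfonyl 21′-silyl ether F3. PdCl2(dppp)/LiBHEt3 should give the sulfone-free 21′-silyl ether F4. PPTS in MeOH should remove only the primary TBS group to give the 21′-allylic alcohol F5, PPh3/CCl4 should give the 21′-allylic chloride F6, and Stille coupling of F6 with 22 under the conditions of step 17 should give 26.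

3. Step 17. Syn/anti isomerization of the 2-methyl-π-allyl-palladium intermediate may erode the C19′=C20′ geometry, coupling may occur at the wrong allyl terminus, or Pd(0) may ionize the allylic sulfone. The fallback sets out from 21 and 8 and comes back at 23; it uses copper instead of palladium and the alkyne instead of the stannane. Cu(I)-catalysed coupling of the terminal alkyne 8 with 21 (CuI, K2CO3, NaI, DMF, rt) should give the skipped enyne (6E,10S,14E,18E,22E)-2,6,10,14,18,22-hexamethyl-24-(phenylsulfonyl)tetracosa-2,6,14,18,22-pentaen-11-yn-10-ol F7. Hydroxyl-directed trans-hydroalumination with Red-Al (THF, −20 → 0 °C) and protonolysis should then give the E-allylic alcohol 23.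

Further compounds
F1 | step 9 | 5-[(3S,6E)-3-hydroxy-3,7,11-trimethyldodeca-6,10-dien-1-yl]-4,4-dimethoxy-2,3-dimethylcyclohexa-2,5-dien-1-one | CC(C)=CCC/C(C)=C/CC[C@](C)(O)CCC1=CC(=O)C(C)=C(C)C1(OC)OC
F2 | step 19 | tert-butyl(dimethyl){[(2E,6E,10E)-2,6,10-trimethyl-12-(phenylsulfonyl)dodeca-2,6,10-trien-1-yl]oxy}silane | CC(C)(C)[Si](C)(C)OC/C(C)=C/CC/C(C)=C/CC/C(C)=C/CS(=O)(=O)c1ccccc1
F3 | step 19 | (2S)-chroman 6-TIPS ether with a (3E,7E,11E,15E,19E)-21-(tert-butyldimethylsilyloxy)-4,8,12,16,20-pentamethyl-10-(phenylsulfonyl)henicosa-3,7,11,15,19-pentaen-1-yl chain on C2 (both C10′ epimers) | CC(C)(C)[Si](C)(C)OC/C(C)=C/CC/C(C)=C/CC/C(C)=C/C(C/C(C)=C/CC/C(C)=C/CC[C@@]1(C)CCc2cc(O[Si](C(C)C)(C(C)C)C(C)C)c(C)c(C)c2O1)S(=O)(=O)c1ccccc1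
F4 | step 19 | (2S)-chroman 6-TIPS ether with a (3E,7E,11E,15E,19E)-21-(tert-butyldimethylsilyloxy)-4,8,12,16,20-pentamethylhenicosa-3,7,11,15,19-pentaen-1-yl chain on C2 | CC(C)(C)[Si](C)(C)OC/C(C)=C/CC/C(C)=C/CC/C(C)=C/CC/C(C)=C/CC/C(C)=C/CC[C@@]1(C)CCc2cc(O[Si](C(C)C)(C(C)C)C(C)C)c(C)c(C)c2O1
F5 | step 19 | (2E,6E,10E,14E,18E)-2,6,10,14,18-pentamethyl-21-[(2S)-2,7,8-trimethyl-6-{[tri(propan-2-yl)silyl]oxy}-3,4-dihydro-2H-chromen-2-yl]henicosa-2,6,10,14,18-pentaen-1-ol | OC/C(C)=C/CC/C(C)=C/CC/C(C)=C/CC/C(C)=C/CC/C(C)=C/CC[C@@]1(C)CCc2cc(O[Si](C(C)C)(C(C)C)C(C)C)c(C)c(C)c2O1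
F6 | step 19 | {[(2S)-2-[(3E,7E,11E,15E,19E)-21-chloro-4,8,12,16,20-pentamethylhenicosa-3,7,11,15,19-pentaen-1-yl]-2,7,8-trimethyl-3,4-dihydro-2H-chromen-6-yl]oxy}tri(propan-2-yl)silane | ClC/C(C)=C/CC/C(C)=C/CC/C(C)=C/CC/C(C)=C/CC/C(C)=C/CC[C@@]1(C)CCc2cc(O[Si](C(C)C)(C(C)C)C(C)C)c(C)c(C)c2O1
F7 | step 17 | (6E,10S,14E,18E,22E)-2,6,10,14,18,22-hexamethyl-24-(phenylsulfonyl)tetracosa-2,6,14,18,22-pentaen-11-yn-10-ol | CC(C)=CCC/C(C)=C/CC[C@](C)(O)C#CC/C(C)=C/CC/C(C)=C/CC/C(C)=C/CS(=O)(=O)c1ccccc1
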